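## The problem

Target 25 is the ether between the 4-OH of one guaiacyl ring of (−)-pinoresinol and C8″ of an erythro guaiacylglycerol unit. With the core numbered aryl B–C7–C8(C9)–C8′(C9′)–C7′–aryl A and the side chain C7″(aryl C)–C8″–C9″, the configuration is 7R,8S,7′R,8′S,7″R,8″S. The core is a cis-fused 3,7-dioxabicyclo[3.3.0]octane: ring 1 (C7–O–C9′–C8′–C8) and ring 2 (C7′–O–C9–C8–C8′) share the C8–C8′ bond, and both aryl groups lie on the convex face. The four core centres depend on one another, so one resolved centre (C7) can direct C8 and C8′ by facial control and, less reliably, C7′. The two side-chain centres are insulated from the core by an aromatic ring and need an external controller, and the required erythro relationship is not the one a syn-selective aldol gives directly. The two core aryl groups are constitutionally alike, yet only aryl B carries the ether, so they must be told apart from the first step or by a statistical reaction later. The fragile elements confine the last steps to neutral, non-reductive conditions: the benzylic ether carbons C7 and C7′ are ionised by acid with epimerisation and cleaved by hydrogenolysis, the C7″ carbinol para to a phenolic oxygen forms a quinone methide once that phenol is free, and the free phenols are oxidation-prone. The enabling feature is that ring 2 contains the three-atom unit C7′–O–C9 spanning the neighbouring carbons C8′ and C8: with ring 1 written at lactone level (C9′ as carbonyl), C8=C8′ is the electron-poor double bond of a γ-aryl butenolide made of C7, O, C9′, C8′ and C8, and C7′–O–C9 is the carbonyl ylide of the aryl A aldehyde, so one [3+2] cycloaddition forms C7′–C8′ and C8–C9 and closes ring 2.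

## Retrosynthesis

**25 ⇒ 24.** The last bonds cut are the two O–allyl bonds on aryl A and aryl C. Benzyl ethers would need hydrogenolysis, which threatens the C7–O and C7′–O bonds, and acid-labile acetals would expose the C7″ carbinol to ionisation. Nothing is simplified in the skeleton; the forward step must be a neutral allyl transfer that tolerates two phenols, a benzylic alcohol and the benzylic ethers.

**24 ⇒ 23 ⇒ 22 ⇒ 20 + 9.** Diol 24 is traced to the 4-nitrobenzoate 23 (reduction of ester and imide), 23 to the threo aldol 22 (inversion at C7″), and 22 is cut at C7″–C8″ into glycolyl imide 20 and O-allylvanillin 9. Cutting O–C8″ instead would ask the phenol for an SN2 reaction at a secondary carbon flanked by two oxygenated carbons. An ester-enolate aldol leans erythro but is racemic in the chain. The auxiliary aldol fixes C8″ absolutely and gives a defined C7″ that one Mitsunobu inversion corrects. This removes aryl C and both side-chain centres. The forward steps must give a clean syn-aldol beside the furofuran and an SN2-type inversion at an electron-rich benzylic carbinol.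

**20 ⇒ 18 + 19; 18 ⇒ 17.** The aryl B O–CH2 bond is cut (phenoxide alkylation) to phenol 18 and chloroacetyl imide 19; 18 comes from its SEM ether 17. SEM is preferred to a methoxymethyl ether because soluble fluoride, not acid, removes it, so the benzylic ethers never meet acid. The forward step needs O-alkylation without acyl transfer from the imide.

**17 ⇒ 15 ⇒ 14.** The C9′–O bond of ring 1 is cut to diol 15, and C9′ is raised to the carboxyl level in lactone 14. This is chosen because the lactone carbonyl is what makes C8=C8′ electron-poor in the next cut. In the forward direction the closure must use the C7 oxygen as nucleophile so that C7 keeps its configuration.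

**14 ⇒ 8 + 12 (through ylide 13).** The bonds C7′–C8′ and C8–C9 are cut together. Against cutting C8–C8′ (radical chemistry) or the aryl–C bonds (see below), this cut removes ring 2 and three stereocentres at once and separates two halves that already carry different phenol protection. The precursors are a monocyclic butenolide 8 with one stereocentre and a racemic α-chloro ether 12. The forward reaction must attack the face anti to aryl B, bond C9 to the β-carbon C8, and place aryl A exo.

**8 ⇒ 7 ⇒ 5 ⇒ 4 ⇒ 2 + 3 (and 6); 2 ⇒ 1.** The C8=C8′ bond is cut by ring-closing metathesis to acrylate 7, the ester bond gives carbinol 5 and acryloyl chloride 6, and the C7–vinyl bond gives O-SEM-vanillin 2 and vinylmagnesium bromide 3. A direct catalytic asymmetric vinylation with the parent vinyl group is less well established than a kinetic resolution of racemic 4, so 5 is taken from 4 by resolution, at the cost of half the material. Compound 2 comes from vanillin 1.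

**12 ⇒ 11 ⇒ 9 + 10; 9 ⇒ 1.** The C–Cl bond is traced to the bis(silylmethyl) acetal 11 (acetal cleavage by an acid chloride), and 11 to aldehyde 9 and (trimethylsilyl)methanol 10. Aldehyde 9 comes from vanillin 1 and serves twice, as source of aryl A and of aryl C.

## Roads not taken

**Alternative 1:** The cut is at the two aryl–carbon bonds (aryl B–C7 and aryl A–C7′), with the bicyclic core made first as the bis-lactol diacetate A2. In the key step BF3·OEt2 ionises each anomeric acetate in turn and the arylzinc reagent A3 adds to each oxocarbenium ion from the convex face, giving pinoresinol bis-TIPS ether A1.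
- Merits: both aryl groups and both benzylic centres arrive in one operation, the outcome does not depend on the anomeric configuration of A2, and the route to the core is clearly shorter than the chosen one.
- Weak points for this target: the two aryl groups are identical. Because A1 is C2-symmetric, removing either silyl group gives the same mono-phenol, so a statistical desymmetrisation is workable but loses roughly half the material per pass. The absolute configuration must come from enantiopure A2, which needs its own asymmetric synthesis. The products are electron-rich benzylic ethers left in contact with the Lewis acid that made them, so drift to the epi series is built in.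
- Comparison: in convergence and step count this road is better. The chosen plan sets against it phenol differentiation from the first step, absolute configuration from one resolved carbinol, and no Lewis acid on the finished benzylic ethers.

**Alternative 2:** The cut is at C7–C8, C7′–C8′ and both acyl C–O bonds. In the key step 2,5-bis(trimethylsilyloxy)furan A5 adds twice to TIPS-vanillin A6 under a Ti(OiPr)4/BINOL Lewis acid, and the aldolate oxygens lactonise to the dilactone A4.
- Merits: it is the shortest construction on paper, with four stereocentres and both rings from achiral components under catalytic enantiocontrol, which avoids the material loss of a resolution.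
- Weak points: one catalyst must control two successive aldol events (syn/anti twice, plus the relative sense across C8–C8′), and the second nucleophile is no longer the symmetrical dienolate. Both C9 and C9′ arrive at carboxyl level, so two lactones must be taken down to ethers without disturbing the enolisable C8/C8′ centres or ionising the benzylic positions. The product is again symmetrical.
- Comparison: fewer steps and no resolution speak for this road. The chosen plan has only one lactone to reduce, brings C9 in at the ether oxidation level, and keeps the aryl groups distinct.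

**Alternative 3:** The cut is at C8–C8′ and C7′–O. In the key step Cp2TiCl (trivalent titanium) opens the oxirane of the epoxy cinnamyl ether A8 to a C8 radical, which cyclises 5-exo onto the cinnamyl double bond; iodine then converts the benzylic C7′ centre into the C7′–O bond with the C9 alkoxide, giving 4-O-allyl-4′-O-TIPS-pinoresinol A7.
- Merits: the unsymmetrical, orthogonally protected core comes directly from one carbinol stereocentre, in fewer steps than the chosen route needs to reach 17, and the chiral epoxy alcohol behind A8 is easy to obtain.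
- Weak points: the C8 radical is planar, so C8 and C8′ depend on a radical transition state steered only by the C7 substituent, and C7′ on an ionic closure. Reduction of the benzylic radical without ring closure competes, titanium is stoichiometric, and the silyl ether meets iodine.
- Comparison: in step count and phenol differentiation this road is as good or better. The chosen plan offers a concerted, suprafacial bond formation that enforces the cis fusion and relays C7 to C8/C8′ across a rigid ring face. At C7′ the two plans are about equally uncertain.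

Key step: step 9

## Remarks before the steps

- Assumption: the stereodescriptors of the target are read from its structure as 7R,8S,7′R,8′S,7″R,8″S, i.e. a (−)-pinoresinol core with an erythro side chain.
- Assumption: (R)-4-benzyl-3-(chloroacetyl)oxazolidin-2-one (19) is purchased; otherwise it is one N-acylation away from (R)-4-benzyloxazolidin-2-one.
- SEM = 2-(trimethylsilyl)ethoxymethyl. "PinO" = 4-{(1R,3aS,4R,6aS)-4-[4-(allyloxy)-3-methoxyphenyl]tetrahydro-1H,3H-furo[3,4-c]furan-1-yl}-2-methoxyphenoxy, the phenoxy residue of 18.

## Route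

Step 1
Reactants: 1 vanillin
Product: 2 3-methoxy-4-{[2-(trimethylsilyl)ethoxy]methoxy}benzaldehyde (O-SEM-vanillin)
Conditions: SEMCl, i-Pr2NEt, CH2Cl2, 0 °C → rt
Reagents that add atoms: 2-(trimethylsilyl)ethoxymethyl chloride, C[Si](C)(C)CCOCCl
Why: O-alkylation of the phenol by a chloromethyl ether (acetal protection). SEM survives Grignard reagent, hydride, metathesis and solid CsF and is later removed by soluble fluoride without acid.

Step 2
Reactants: 2 O-SEM-vanillin; 3 vinylmagnesium bromide
Product: 4 rac-1-(3-methoxy-4-SEM-oxyphenyl)prop-2-en-1-ol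
Conditions: THF, −78 → 0 °C; aq. NH4Cl work-up
Reagents that add atoms: none
Why: Grignard 1,2-addition to an aryl aldehyde; the racemic carbinol is resolved in the next step.

Step 3
Reactants: 4 racemic allylic alcohol
Product: 5 (R)-1-(3-methoxy-4-SEM-oxyphenyl)prop-2-en-1-ol
Conditions: Ti(OiPr)4, D-(−)-DIPT, t-BuOOH (0.6 equiv), 4 Å MS, CH2Cl2, −20 °C
Reagents that add atoms: none
Why: Sharpless kinetic resolution. With D-(−)-DIPT the S carbinol should be epoxidised faster (the aryl group takes the place of the alkyl group of the usual model and outranks vinyl, which reverses the familiar descriptor), so running past half conversion should leave (R)-5 in high enantiomeric purity and set C7. At most half of 4 can be carried on.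

Step 4
Reactants: 5 (R)-allylic alcohol; 6 acryloyl chloride
Product: 7 (R)-1-(3-methoxy-4-SEM-oxyphenyl)prop-2-en-1-yl prop-2-enoate
Conditions: Et3N, CH2Cl2, −20 → 0 °C
Reagents that add atoms: none
Why: O-acylation of a secondary alcohol by an acid chloride; low temperature and amine base keep the electron-rich allylic ester from ionising or rearranging.

Step 5
Reactants: 7 allylic acrylate
Product: 8 (R)-5-(3-methoxy-4-SEM-oxyphenyl)furan-2(5H)-one (γ-aryl butenolide)
Conditions: second-generation Grubbs catalyst (5 mol %), CH2Cl2, 40 °C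
Reagents that add atoms: none
Why: Ring-closing metathesis of an allylic acrylate to a butenolide, a standard use of this catalyst; the neutral medium leaves the base-sensitive C7–H untouched.

Step 6
Reactants: 1 vanillin
Product: 9 4-(allyloxy)-3-methoxybenzaldehyde (O-allylvanillin)
Conditions: allyl bromide, K2CO3, acetone, reflux
Reagents that add atoms: allyl bromide, C=CCBr
Why: Williamson ether synthesis on the phenoxide. The allyl ether is stable to acid chloride, fluoride, hydride and boron enolates and is removed at the end under neutral palladium catalysis.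

Step 7
Reactants: 9 O-allylvanillin; 10 (trimethylsilyl)methanol
Product: 11 1-(allyloxy)-4-{bis[(trimethylsilyl)methoxy]methyl}-2-methoxybenzene (bis(silylmethyl) acetal of 9)
Conditions: 10 (2.2 equiv), PPTS (cat.), benzene, reflux, Dean–Stark
Reagents that add atoms: none
Why: Acid-catalysed acetalisation driven by azeotropic removal of water; the primary α-silyl alcohol behaves as an ordinary alcohol.

Step 8
Reactants: 11 bis(silylmethyl) acetal
Product: 12 1-(allyloxy)-4-{chloro[(trimethylsilyl)methoxy]methyl}-2-methoxybenzene (racemic α-chloro ether)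
Conditions: AcCl, SOCl2 (cat.), CH2Cl2, 0 °C → rt; volatiles removed, used crude
Reagents that add atoms: acetyl chloride, CC(=O)Cl
Why: Cleavage of an acetal by an acid chloride to the α-chloro ether, one alkoxy group leaving as its acetate. The para-alkoxy group makes the chloride very labile, so the product is used at once without purification.

Step 9
Reactants: 8 γ-aryl butenolide; 12 α-chloro ether
Product: 14 (3R,3aS,6R,6aR)-6-[4-(allyloxy)-3-methoxyphenyl]-3-(3-methoxy-4-SEM-oxyphenyl)tetrahydro-1H,3H-furo[3,4-c]furan-1-one (furofuranone; C9′ is the lactone carbonyl), via carbonyl ylide 13 (not isolated)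
Conditions: 12 (2.5 equiv), CsF (4 equiv), MeCN, 0 °C → rt
Reagents that add atoms: none
Why: Fluoride attacks silicon of 12 while chloride leaves (1,3-elimination through the aryl-stabilised oxocarbenium ion), releasing the non-stabilised carbonyl ylide 13, whose negative charge sits mainly on the unsubstituted terminus C9 because the electron-rich aryl group disfavours carbanion character at C7′. The closest known reaction type is the CsF-induced generation of such ylides from α-chloroalkyl (trimethylsilyl)methyl ethers and their [3+2] cycloaddition to α,β-unsaturated esters, of which 8 is a cyclic member. Ring 2 closes in a concerted cycloaddition that is suprafacial on both partners, C9 bonding to the β-carbon C8 and C7′ to the α-carbon C8′, so the cis ring fusion is obligatory. C8 and C8′ are set by substrate control: the ylide approaches the butenolide face anti to aryl B at C7, the usual behaviour of γ-substituted butenolides. C7′ is set by the orientation of the ylide: in the favoured arrangement the anti-configured ylide lies with its oxygen and aryl A turned away from the lactone ring (exo), which places aryl A trans to the C8′–C9′ bond. Regiochemistry follows the dipole polarity and is reinforced by sterics, since the unsubstituted terminus is the one that must bond next to C7. The step therefore needs face, regio and exo selectivity; the first two rest on the substrate, the third only on sterics. Excess 12, low temperature and the sparing solubility of CsF in MeCN are meant to keep base contact with the acidic C7–H of 8 short.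

Step 10
Reactants: 14 furofuranone
Product: 15 (R)-{(3S,4S,5R)-5-[4-(allyloxy)-3-methoxyphenyl]-4-(hydroxymethyl)oxolan-3-yl}(3-methoxy-4-SEM-oxyphenyl)methanol (C7,C9′-diol)
Conditions: LiAlH4, THF, 0 °C
Reagents that add atoms: none
Why: Hydride reduction of a lactone to the 1,4-diol; the ethers, the SEM acetal and the four stereocentres are not affected.

Step 11
Reactants: 15 diol
Product: 17 (1R,3aS,4R,6aS)-1-[4-(allyloxy)-3-methoxyphenyl]-4-(3-methoxy-4-SEM-oxyphenyl)tetrahydro-1H,3H-furo[3,4-c]furan [(−)-pinoresinol 4-O-SEM 4′-O-allyl diether], via primary mesylate 16 (not isolated)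
Conditions: MsCl (1.1 equiv), Et3N, CH2Cl2, 0 °C → rt
Reagents that add atoms: none
Why: Selective sulfonylation of the primary alcohol followed by intramolecular Williamson etherification (5-exo-tet) by the C7 hydroxyl. The C7 oxygen is the nucleophile, so C7 keeps its configuration and ring 1 closes with aryl B exo.

Step 12
Reactants: 17 SEM/allyl diether
Product: 18 4-{(1R,3aS,4R,6aS)-4-[4-(allyloxy)-3-methoxyphenyl]tetrahydro-1H,3H-furo[3,4-c]furan-1-yl}-2-methoxyphenol [(−)-pinoresinol mono-O-allyl ether]
Conditions: TBAF, THF–DMPU, 60 °C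
Reagents that add atoms: none
Why: Fluoride-induced fragmentation of the SEM acetal (attack at silicon, loss of ethylene and formaldehyde); the basic medium spares the acid-labile benzylic ethers and the allyl ether.

Step 13
Reactants: 18 phenol; 19 (R)-4-benzyl-3-(chloroacetyl)oxazolidin-2-one
Product: 20 (R)-4-benzyl-3-[(PinO)acetyl]oxazolidin-2-one
Conditions: K2CO3, NaI (cat.), MeCN, rt → 40 °C
Reagents that add atoms: none
Why: Williamson alkylation of the phenoxide by an α-halo imide with iodide (Finkelstein) activation; the weak base limits attack at the imide carbonyl groups.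

Step 14
Reactants: 20 aryloxyacetyl imide; 9 O-allylvanillin
Product: 22 (R)-4-benzyl-3-[(2R,3S)-3-[4-(allyloxy)-3-methoxyphenyl]-3-hydroxy-2-(PinO)propanoyl]oxazolidin-2-one (threo aldol), via dibutylboron enolate 21 (not isolated)
Conditions: Bu2BOTf, i-Pr2NEt, CH2Cl2, −78 → 0 °C; then 9, −78 → 0 °C; pH 7 buffer, MeOH, H2O2
Reagents that add atoms: none
Why: Evans syn-aldol reaction of a glycolate imide. The Z boron enolate reacts through a Zimmerman–Traxler chair on the face away from the benzyl group of the R auxiliary, which sets C8″ (S in the final diol) and gives C7″ as S, i.e. the threo adduct. The amine-buffered Lewis acid at low temperature should leave the benzylic ethers alone.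

Step 15
Reactants: 22 threo aldol
Product: 23 (1R,2R)-1-[4-(allyloxy)-3-methoxyphenyl]-3-[(R)-4-benzyl-2-oxooxazolidin-3-yl]-3-oxo-2-(PinO)propyl 4-nitrobenzoate
Conditions: 4-O2NC6H4CO2H, PPh3, DIAD, THF, 0 °C → rt
Reagents that add atoms: 4-nitrobenzoic acid, O=C(O)c1ccc(cc1)[N+](=O)[O-]
Why: Mitsunobu reaction; SN2 displacement of the alkoxyphosphonium ion by the carboxylate inverts C7″ from S to R and turns the threo into the erythro series.

Step 16
Reactants: 23 erythro 4-nitrobenzoate
Product: 24 (1R,2S)-1-[4-(allyloxy)-3-methoxyphenyl]-2-(PinO)propane-1,3-diol (bis-allyl ether of the target)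
Conditions: LiBH4, MeOH (2 equiv), THF, 0 °C → rt
Reagents that add atoms: none
Why: Borohydride reduction cleaves the N-acyl oxazolidinone to the primary alcohol and reduces the activated aryl ester, freeing the C7″ hydroxyl; no stereocentre is touched.

Step 17
Reactants: 24 bis-allyl ether
Product: 25 (1R,2S)-1-(4-hydroxy-3-methoxyphenyl)-2-{4-[(1R,3aS,4R,6aS)-4-(4-hydroxy-3-methoxyphenyl)tetrahydro-1H,3H-furo[3,4-c]furan-1-yl]-2-methoxyphenoxy}propane-1,3-diol (CNP0172915.1)
Conditions: Pd(PPh3)4 (10 mol %), morpholine, THF, rt
Reagents that add atoms: none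
Why: Tsuji–Trost-type allyl transfer: zerovalent palladium ionises both aryl allyl ethers to π-allyl complexes that morpholine traps. The neutral conditions leave the benzylic alcohol, the benzylic ethers and the phenols intact.

## Compound list

1 | vanillin (4-hydroxy-3-methoxybenzaldehyde) | COc1cc(C=O)ccc1O | starting material
2 | 3-methoxy-4-{[2-(trimethylsilyl)ethoxy]methoxy}benzaldehyde | COc1cc(C=O)ccc1OCOCC[Si](C)(C)C | intermediate
3 | vinylmagnesium bromide | C=C[Mg]Br | starting material
4 | rac-1-(3-methoxy-4-SEM-oxyphenyl)prop-2-en-1-ol | COc1cc(C(O)C=C)ccc1OCOCC[Si](C)(C)C | intermediate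
5 | (R)-1-(3-methoxy-4-SEM-oxyphenyl)prop-2-en-1-ol | COc1cc([C@H](O)C=C)ccc1OCOCC[Si](C)(C)C | intermediate
6 | acryloyl chloride | C=CC(=O)Cl | starting material
7 | (R)-1-(3-methoxy-4-SEM-oxyphenyl)prop-2-en-1-yl prop-2-enoate | COc1cc([C@H](OC(=O)C=C)C=C)ccc1OCOCC[Si](C)(C)C | intermediate
8 | (R)-5-(3-methoxy-4-SEM-oxyphenyl)furan-2(5H)-one | COc1cc([C@@H]2OC(=O)C=C2)ccc1OCOCC[Si](C)(C)C | intermediate
9 | 4-(allyloxy)-3-methoxybenzaldehyde | COc1cc(C=O)ccc1OCC=C | intermediate
10 | (trimethylsilyl)methanol | C[Si](C)(C)CO | starting material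
11 | 1-(allyloxy)-4-{bis[(trimethylsilyl)methoxy]methyl}-2-methoxybenzene | COc1cc(C(OC[Si](C)(C)C)OC[Si](C)(C)C)ccc1OCC=C | intermediate
12 | 1-(allyloxy)-4-{chloro[(trimethylsilyl)methoxy]methyl}-2-methoxybenzene (racemic) | COc1cc(C(Cl)OC[Si](C)(C)C)ccc1OCC=C | intermediate
13 | carbonyl ylide [4-(allyloxy)-3-methoxybenzylidene]oxonium methylide (not isolated) | [CH2-][O+]=Cc1ccc(OCC=C)c(OC)c1 | intermediate
14 | (3R,3aS,6R,6aR)-6-[4-(allyloxy)-3-methoxyphenyl]-3-(3-methoxy-4-SEM-oxyphenyl)tetrahydro-1H,3H-furo[3,4-c]furan-1-one | C[Si](C)(C)CCOCOc1ccc([C@@H]2OC(=O)[C@@H]3[C@H]2CO[C@H]3c2ccc(OCC=C)c(OC)c2)cc1OC | intermediate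
15 | (R)-{(3S,4S,5R)-5-[4-(allyloxy)-3-methoxyphenyl]-4-(hydroxymethyl)oxolan-3-yl}(3-methoxy-4-SEM-oxyphenyl)methanol | C[Si](C)(C)CCOCOc1ccc([C@H](O)[C@@H]2CO[C@@H](c3ccc(OCC=C)c(OC)c3)[C@@H]2CO)cc1OC | intermediate
16 | primary methanesulfonate of 15 at C9′ (not isolated) | C[Si](C)(C)CCOCOc1ccc([C@H](O)[C@@H]2CO[C@@H](c3ccc(OCC=C)c(OC)c3)[C@@H]2COS(C)(=O)=O)cc1OC | intermediate
17 | (1R,3aS,4R,6aS)-1-[4-(allyloxy)-3-methoxyphenyl]-4-(3-methoxy-4-SEM-oxyphenyl)tetrahydro-1H,3H-furo[3,4-c]furan | C[Si](C)(C)CCOCOc1ccc([C@@H]2OC[C@@H]3[C@H]2CO[C@H]3c2ccc(OCC=C)c(OC)c2)cc1OC | intermediate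
18 | 4-{(1R,3aS,4R,6aS)-4-[4-(allyloxy)-3-methoxyphenyl]tetrahydro-1H,3H-furo[3,4-c]furan-1-yl}-2-methoxyphenol | COc1cc([C@@H]2OC[C@@H]3[C@H]2CO[C@H]3c2ccc(OCC=C)c(OC)c2)ccc1O | intermediate
19 | (R)-4-benzyl-3-(chloroacetyl)oxazolidin-2-one | ClCC(=O)N1[C@H](Cc2ccccc2)COC1=O | starting material
20 | (R)-4-benzyl-3-[(PinO)acetyl]oxazolidin-2-one | O=C(COc1ccc([C@@H]2OC[C@@H]3[C@H]2CO[C@H]3c2ccc(OCC=C)c(OC)c2)cc1OC)N1[C@H](Cc2ccccc2)COC1=O | intermediate
21 | Z dibutylboron enolate of 20 (not isolated) | CCCCB(CCCC)O/C(=C\Oc1ccc([C@@H]2OC[C@@H]3[C@H]2CO[C@H]3c2ccc(OCC=C)c(OC)c2)cc1OC)N1[C@H](Cc2ccccc2)COC1=O | intermediate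
22 | (R)-4-benzyl-3-[(2R,3S)-3-[4-(allyloxy)-3-methoxyphenyl]-3-hydroxy-2-(PinO)propanoyl]oxazolidin-2-one | O=C([C@H](Oc1ccc([C@@H]2OC[C@@H]3[C@H]2CO[C@H]3c2ccc(OCC=C)c(OC)c2)cc1OC)[C@@H](O)c1ccc(OCC=C)c(OC)c1)N1[C@H](Cc2ccccc2)COC1=O | intermediate
23 | (1R,2R)-1-[4-(allyloxy)-3-methoxyphenyl]-3-[(R)-4-benzyl-2-oxooxazolidin-3-yl]-3-oxo-2-(PinO)propyl 4-nitrobenzoate | O=C([C@H](Oc1ccc([C@@H]2OC[C@@H]3[C@H]2CO[C@H]3c2ccc(OCC=C)c(OC)c2)cc1OC)[C@H](OC(=O)c1ccc(cc1)[N+](=O)[O-])c1ccc(OCC=C)c(OC)c1)N1[C@H](Cc2ccccc2)COC1=O | intermediate
24 | (1R,2S)-1-[4-(allyloxy)-3-methoxyphenyl]-2-(PinO)propane-1,3-diol | COc1cc([C@@H](O)[C@H](CO)Oc2ccc([C@@H]3OC[C@@H]4[C@H]3CO[C@H]4c3ccc(OCC=C)c(OC)c3)cc2OC)ccc1OCC=C | intermediate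
25 | (1R,2S)-1-(4-hydroxy-3-methoxyphenyl)-2-{4-[(1R,3aS,4R,6aS)-4-(4-hydroxy-3-methoxyphenyl)tetrahydro-1H,3H-furo[3,4-c]furan-1-yl]-2-methoxyphenoxy}propane-1,3-diol | COc1cc([C@@H](O)[C@H](CO)Oc2ccc([C@@H]3OC[C@@H]4[C@H]3CO[C@H]4c3ccc(O)c(OC)c3)cc2OC)ccc1O | target

## Step count and risks

Total: 17 steps. Longest linear sequence: 14 steps (1 → 2 → 4 → 5 → 7 → 8 → 14 → 15 → 17 → 18 → 20 → 22 → 23 → 24 → 25); the branch 1 → 9 → 11 → 12 joins at step 9, and 9 is used again in step 14.

**Step 9 (key step).** Three things are most likely to go wrong: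
- insufficient exo preference, which gives the C7′ epimer with aryl A on the concave face, because only sterics oppose it;
- partial reversal of regiochemistry;
- deprotonation of the acidic C7–H of the butenolide by fluoride or by the ylide, with loss of enantiomeric purity or isomerisation to the 2(3H)-furanone.

The fallback gives up the cycloaddition for the tandem conjugate addition–aldol route on a chiral γ-alkoxybutenolide. It sets out from 2 and 9 and comes back at 17.
- Aldehyde 2 is converted with propane-1,3-dithiol and catalytic iodine into 2-(3-methoxy-4-SEM-oxyphenyl)-1,3-dithiane F1.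
- Lithiated F1 adds to (5S)-5-[(1S,2R,5S)-menthyloxy]furan-2(5H)-one F2 (made from furfural by photo-oxygenation and acetalisation with (+)-menthol) anti to the menthyloxy group. The lactone enolate is trapped with aldehyde 9 trans to the new substituent, giving the tandem adduct F3, which has the correct C8/C8′ configuration.
- MeI/CaCO3 in aqueous MeCN removes the dithiane to give the ketone F4.
- LiAlH4 reduces ketone, lactone and acetal carbon to the tetraol F5, releasing menthol.
- MsCl/Et3N closes both rings through the electron-rich benzylic cations, a mode of closure known to favour the di-exo furofuran, to give 17.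

**Step 15.** The alkoxyphosphonium ion of an electron-rich benzylic carbinol may ionise, which erodes the inversion, or the β-hydroxy imide may eliminate to the enimide. The fallback replaces substitution by an oxidation–reduction sequence. It sets out from 22 and comes back at 24.
- LiBH4 removes the auxiliary to give the threo diol F6.
- TBSCl/imidazole silylates the primary hydroxyl to give the silyl ether F7.
- Dess–Martin periodinane (NaHCO3 buffer) gives the aryl ketone F8.
- Zn(BH4)2 in Et2O at low temperature reduces F8 under chelation control (zinc bridging the carbonyl and aryloxy oxygens, hydride arriving past the small hydrogen on C8″) to the erythro alcohol F9.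
- TBAF gives 24.

**Step 13.** The phenoxide may attack the imide carbonyl groups (acyl transfer, loss of the auxiliary) instead of the CH2–Cl carbon. The fallback builds the imide from the acid. It sets out from 18 and comes back at 20.
- Ethyl bromoacetate/K2CO3 gives the ethyl aryloxyacetate F10.
- LiOH in aqueous THF gives the aryloxyacetic acid F11.
- F11 is activated as its mixed pivalic anhydride (PivCl, Et3N) and coupled with (R)-4-benzyloxazolidin-2-one in the presence of LiCl to give 20.

**Step 3.** Epoxidation of a monosubstituted vinyl group is slow, so the resolution may stall before the recovered alcohol is enantiopure, and the Lewis acid may transpose the electron-rich allylic alcohol. The fallback is an enzymatic resolution. It sets out from 4 and comes back at 5.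
- Candida antarctica lipase B with vinyl acetate acylates the R enantiomer, as the empirical rule for secondary alcohols predicts (aryl large, vinyl medium), giving the (R)-acetate F12, which is separated from the unreacted S alcohol.
- K2CO3 in MeOH cleaves F12 to 5.

## Further compounds

F1 | step 9 | 2-(3-methoxy-4-SEM-oxyphenyl)-1,3-dithiane | COc1cc(C2SCCCS2)ccc1OCOCC[Si](C)(C)C
F2 | step 9 | (5S)-5-{[(1S,2R,5S)-2-isopropyl-5-methylcyclohexyl]oxy}furan-2(5H)-one | O=C1C=C[C@@H](O[C@H]2C[C@@H](C)CC[C@@H]2C(C)C)O1
F3 | step 9 | (3R,4S,5S)-3-{[4-(allyloxy)-3-methoxyphenyl](hydroxy)methyl}-4-[2-(3-methoxy-4-SEM-oxyphenyl)-1,3-dithian-2-yl]-5-[(1S,2R,5S)-menthyloxy]oxolan-2-one (carbinol carbon undefined) | O=C1O[C@H](O[C@H]2C[C@@H](C)CC[C@@H]2C(C)C)[C@@H](C2(c3ccc(OCOCC[Si](C)(C)C)c(OC)c3)SCCCS2)[C@@H]1C(O)c1ccc(OCC=C)c(OC)c1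
F4 | step 9 | 3-{[4-(allyloxy)-3-methoxyphenyl](hydroxy)methyl}-4-(3-methoxy-4-SEM-oxybenzoyl)-5-[(1S,2R,5S)-menthyloxy]oxolan-2-one (ring configuration as in F3) | O=C1O[C@H](O[C@H]2C[C@@H](C)CC[C@@H]2C(C)C)[C@@H](C(=O)c2ccc(OCOCC[Si](C)(C)C)c(OC)c2)[C@@H]1C(O)c1ccc(OCC=C)c(OC)c1
F5 | step 9 | (2S,3S)-2-{[4-(allyloxy)-3-methoxyphenyl](hydroxy)methyl}-3-[hydroxy(3-methoxy-4-SEM-oxyphenyl)methyl]butane-1,4-diol (benzylic carbons undefined) | C[Si](C)(C)CCOCOc1ccc(C(O)[C@H](CO)[C@@H](CO)C(O)c2ccc(OCC=C)c(OC)c2)cc1OC
F6 | step 15 | (1S,2S)-1-[4-(allyloxy)-3-methoxyphenyl]-2-(PinO)propane-1,3-diol (threo diol) | COc1cc([C@H](O)[C@H](CO)Oc2ccc([C@@H]3OC[C@@H]4[C@H]3CO[C@H]4c3ccc(OCC=C)c(OC)c3)cc2OC)ccc1OCC=C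
F7 | step 15 | (1S,2S)-1-[4-(allyloxy)-3-methoxyphenyl]-3-[(tert-butyldimethylsilyl)oxy]-2-(PinO)propan-1-ol | COc1cc([C@H](O)[C@H](CO[Si](C)(C)C(C)(C)C)Oc2ccc([C@@H]3OC[C@@H]4[C@H]3CO[C@H]4c3ccc(OCC=C)c(OC)c3)cc2OC)ccc1OCC=C
F8 | step 15 | (S)-1-[4-(allyloxy)-3-methoxyphenyl]-3-[(tert-butyldimethylsilyl)oxy]-2-(PinO)propan-1-one | COc1cc(C(=O)[C@H](CO[Si](C)(C)C(C)(C)C)Oc2ccc([C@@H]3OC[C@@H]4[C@H]3CO[C@H]4c3ccc(OCC=C)c(OC)c3)cc2OC)ccc1OCC=C
F9 | step 15 | (1R,2S)-1-[4-(allyloxy)-3-methoxyphenyl]-3-[(tert-butyldimethylsilyl)oxy]-2-(PinO)propan-1-ol (erythro) | COc1cc([C@@H](O)[C@H](CO[Si](C)(C)C(C)(C)C)Oc2ccc([C@@H]3OC[C@@H]4[C@H]3CO[C@H]4c3ccc(OCC=C)c(OC)c3)cc2OC)ccc1OCC=C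
F10 | step 13 | ethyl (PinO)acetate | CCOC(=O)COc1ccc([C@@H]2OC[C@@H]3[C@H]2CO[C@H]3c2ccc(OCC=C)c(OC)c2)cc1OC
F11 | step 13 | (PinO)acetic acid | OC(=O)COc1ccc([C@@H]2OC[C@@H]3[C@H]2CO[C@H]3c2ccc(OCC=C)c(OC)c2)cc1OC
F12 | step 3 | (R)-1-(3-methoxy-4-SEM-oxyphenyl)prop-2-en-1-yl acetate | COc1cc([C@H](OC(C)=O)C=C)ccc1OCOCC[Si](C)(C)C
A1 | alternative 1 | pinoresinol bis-TIPS ether (7R,8S,7′R,8′S) | COc1cc([C@@H]2OC[C@@H]3[C@H]2CO[C@H]3c2ccc(O[Si](C(C)C)(C(C)C)C(C)C)c(OC)c2)ccc1O[Si](C(C)C)(C(C)C)C(C)C
A2 | alternative 1 | (3aS,6aS)-tetrahydro-1H,3H-furo[3,4-c]furan-1,4-diyl diacetate (anomeric carbons undefined) | CC(=O)OC1OC[C@@H]2[C@H]1COC2OC(C)=O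
A3 | alternative 1 | (3-methoxy-4-triisopropylsilyloxyphenyl)zinc bromide | COc1cc([Zn]Br)ccc1O[Si](C(C)C)(C(C)C)C(C)C
A4 | alternative 2 | 2,6-diaryl-3,7-dioxabicyclo[3.3.0]octane-4,8-dione bis-TIPS ether (pinoresinol dilactone) | COc1cc([C@@H]2OC(=O)[C@@H]3[C@H]2C(=O)O[C@H]3c2ccc(O[Si](C(C)C)(C(C)C)C(C)C)c(OC)c2)ccc1O[Si](C(C)C)(C(C)C)C(C)C
A5 | alternative 2 | 2,5-bis(trimethylsilyloxy)furan | C[Si](C)(C)Oc1ccc(O[Si](C)(C)C)o1
A6 | alternative 2 | 3-methoxy-4-(triisopropylsilyloxy)benzaldehyde | COc1cc(C=O)ccc1O[Si](C(C)C)(C(C)C)C(C)C
A7 | alternative 3 | 4-O-allyl-4′-O-TIPS-pinoresinol (7R,8S,7′R,8′S) | C=CCOc1ccc([C@@H]2OC[C@@H]3[C@H]2CO[C@H]3c2ccc(O[Si](C(C)C)(C(C)C)C(C)C)c(OC)c2)cc1OC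
A8 | alternative 3 | (E)-3-(3-methoxy-4-triisopropylsilyloxyphenyl)allyl (S)-[4-(allyloxy)-3-methoxyphenyl](oxiran-2-yl)methyl ether (oxirane carbon undefined) | C=CCOc1ccc([C@H](OC/C=C/c2ccc(O[Si](C(C)C)(C(C)C)C(C)C)c(OC)c2)C2CO2)cc1OC
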